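**Assumption:** the quinine-derived 9-amino-9-deoxy-epi-cinchona amine is taken to be the catalyst antipode that sends the phenol to the Si face of the β-carbon of enal 2 (this gives 4S); if the sense proves opposite, the quinidine-derived pseudo-enantiomer is used with no other change.

## The problem

Sideroxylonal A (10) is a 2-aryl-3,4-dialkylchroman. Its fused ring A (OH at C5 and C7, CHO at C6 and C8) and its pendant ring B (a 2,4,6-trihydroxy-3,5-diformylphenyl group on C2) are both fully substituted diformylphloroglucinols. The pyran ring carries three contiguous stereocentres, C2 (R, aryl), C3 (R, isopropyl) and C4 (S, isobutyl), in a 2,3-trans, 3,4-cis arrangement. C4 is a benzylic C–C centre that cannot be corrected once made, so it must be set in absolute terms. C3 is α to a carbonyl group in any lactol or aldehyde precursor and can follow C4 by protonation or equilibration; C2 is a benzylic ether carbon next to a very electron-rich aryl group and can follow C3 by reversible ionisation. The four aryl aldehydes survive neither organolithium reagents nor amine catalysis, and free phloroglucinol rings are oxidation-prone and make the O1–C2 bond acid-labile, so formyl groups and free phenols must come last and the oxygens must travel as robust ethers. The enabling feature is that C4 is a methine on C4a, a carbon ortho to the ring oxygen O1 of a phloroglucinol-type ring, while C2, C3, C4 and their two branches are exactly the ten carbons of the commercial enal 2. A phenol can therefore be joined to 2 through C4–C4a and O1–C2 in one catalytic, enantioselective operation.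

## Retrosynthesis

**10 ⇒ 9 (five O–CH3 bonds).** The five phenols are taken back to methyl ethers. In 9 every methoxy group is ortho to a formyl group, so chelation-assisted cleavage with BCl3 can reach all five. Methyl is preferred to benzyl because it survives aryllithium and TiCl4 chemistry and releases no benzyl cations that could alkylate the rings. The forward step must cleave five ethers without opening the O1–C2 bond.

**9 ⇒ 8 (four aryl–CHO bonds).** The aldehydes are removed next, since they cannot pass through the aryllithium addition or the amine catalysis. The four open positions of 8 (C6, C8 on ring A and C3', C5' on ring B) are the only aromatic C–H bonds and each lies between two oxygens, so exhaustive electrophilic formylation has no regiochemical choice. The forward step must form four C–C bonds in one operation, the second on each ring onto a ring that already carries one formyl group.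

**8 ⇒ 7 (O1–C2).** The pyran ring is opened at O1–C2 rather than at the aryl–oxygen bond C8a–O1. C2 is benzylic to a 2,4,6-trimethoxyphenyl group, so the carbinol of 7 ionises under mild acid and the phenol oxygen closes the ring. Because the closure is reversible, C2 can settle trans to the C3 isopropyl group, and the carbinol configuration of 7 does not matter. The forward step must form the ether without losing the C3 proton from the cation.

**7 ⇒ 4 + 5 (C2–C1' of ring B).** Ring B is attached through C2 only and is symmetrical, so it is cut off as 2,4,6-trimethoxyphenyllithium 6, made from 1,3,5-trimethoxybenzene 5, adding to the aldehyde of the open form 3 of lactol 4. A direct acid-mediated arylation of 4 with 5 would be one step shorter, but it leaves excess nucleophilic arene beside an ionisable product and invites double arylation. The basic addition followed by a separate acid step avoids this. The forward step must add a hindered aryllithium to an α-branched aldehyde faster than it deprotonates C3.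

**4 ⇒ 1 + 2 (C4–C4a and O1–C2).** The lactol is cut into 3,5-dimethoxyphenol 1 and (E)-2-isopropyl-5-methylhex-2-enal 2, both purchased. This cut sets C4 absolutely with a catalyst, brings in both alkyl branches in their final form and needs no protecting-group changes. The forward reaction must achieve conjugate rather than carbonyl addition on a hindered α-branched enal, face control at C4 and the cis relationship at C3.

## Roads not taken

**Alternative 1:** The cut removes C8a–O1, C4a–C4 and O1–C2 together. CsF releases the dimethoxy aryne from silyl triflate A1, which adds across the carbonyl group of enone A2; the ortho-quinone methide formed closes by oxa-6π electrocyclisation to the racemic 2H-chromene A3.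
- Merits: it is more convergent than the chosen plan, since ring B and every skeletal carbon arrive in one step. The methoxy group next to the aryne should direct the carbonyl oxygen to the distal carbon, as the target requires.
- Weak points: A3 is flat at C3 and C4 and racemic at C2, so no stereocentre of the target is set. Hydrogen would add to the tetrasubstituted C3=C4 bond anti to the C2 aryl group and give the 2,3-cis series, so C2 would have to be erased and all three centres set afterwards on a fully substituted chromene. Ketone carbonyls are also poor partners for aryne insertion compared with aldehydes.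
- Comparison: this road wins on convergence. The chosen plan sets against that the absolute configuration at C4 and the C3 relationship already fixed in its key step.

**Alternative 2:** The cut is O1–C2 alone, with C3 carrying a methyl ester in place of isopropyl. K2CO3 in methanol converts phenol A4 to its phenoxide, which adds to the benzylidene carbon and gives chroman ester A5.
- Merits: C3 stays epimerisable, so C2 and C3 can both settle under thermodynamic control relayed from C4. That is a cleaner handle on C3 than enamine protonation, and in this respect the road is better.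
- Weak points: the acceptor carbon bears a strongly donating, doubly ortho-substituted aryl group, so the addition is slow and readily reversed. The ester must later become isopropyl (double methyl addition and deoxygenation), under basic conditions that can reopen the ring. A4 still needs its own asymmetric synthesis of the C4 centre.
- Comparison: the chosen plan carries the isopropyl group from the start and reaches the same oxidation pattern in fewer steps.

**Alternative 3:** The cut is C8a–O1. Pd(OAc)2, a bulky biaryl di-tert-butylphosphine and Cs2CO3 couple the C2 hydroxyl of bromo alcohol A6 with its aryl bromide and give chroman A7, which is the same compound as 8.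
- Merits: no cation is formed at C2, so the three centres are fixed before ring closure and cannot scramble. It is safer than the chosen acid closure in that respect, and it feeds the same end game.
- Weak points: A6 is an open-chain stereotriad that needs several auxiliary- or catalyst-controlled steps. Its hindered secondary benzylic alkoxide on palladium has a β-hydrogen and can collapse to the ketone with loss of bromide.
- Comparison: the chosen plan accepts a cationic closure because the C2 epimer of 8 would suffer a syn-diaxial clash, so equilibration should correct C2 on its own.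

Key step: step 1

## Route

Step 1
Reactants: 1 3,5-dimethoxyphenol; 2 (E)-2-isopropyl-5-methylhex-2-enal
Product: 4 (3R,4S)-4-isobutyl-3-isopropyl-5,7-dimethoxychroman-2-ol (3,4-cis; both C2 anomers), via open-chain hydroxy aldehyde 3 (not isolated)
Conditions: 9-amino-9-deoxy-epi-quinine (20 mol%), CF3CO2H (40 mol%), 1 (2 equiv), toluene, rt → 40 °C
Reagents that add atoms: none
Why: Iminium-ion Friedel–Crafts conjugate addition with hemiacetal closure: the primary amine (needed because the α-isopropyl group of 2 blocks secondary amines) condenses with 2 to an iminium ion, an ortho carbon of 1 adds to its β-carbon (C4–C4a), the enamine is protonated at C3 and hydrolysed to 3, and the phenol oxygen adds to the aldehyde (O1–C2). The closest known reactions are the amine-catalysed Friedel–Crafts/lactolisation of electron-rich phenols with β-substituted enals and the primary-amine iminium activation of α-branched enals toward indoles; this step joins the two. The pyran ring closes in a 6-exo-trig mode, the C=O bond of 3 lying outside the new ring. C4 is set by the catalyst: the protonated quinuclidine and its counter-anion hold the phenol OH by hydrogen bonding and deliver the ortho carbon to the Si face of the β-carbon, which gives 4S. C3 is set by protonation of the enamine and, staying α to the aldehyde of 3, should settle by epimerisation through 3 into the lactol with the isobutyl group pseudo-axial (away from the C5 methoxy group) and the isopropyl group equatorial, i.e. 3,4-cis (3R). C2 forms as an anomeric mixture, which is harmless because this carbon is ionised in step 3. The step needs 1,4- rather than 1,2-addition (the acidic medium and the single β-substituent favour conjugate attack; 1,2-attack would end in a 2H-chromene), ortho rather than para attack (the hydrogen-bonded OH directs to the two equivalent ortho carbons and the para carbon lies between two methoxy groups) and mono-alkylation (1 is in excess and 4 has no free phenol left to bind the catalyst).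

Step 2
Reactants: 4 (3R,4S)-4-isobutyl-3-isopropyl-5,7-dimethoxychroman-2-ol; 5 1,3,5-trimethoxybenzene
Product: 7 (2R,3S)-3-(2-hydroxy-4,6-dimethoxyphenyl)-2-isopropyl-5-methyl-1-(2,4,6-trimethoxyphenyl)hexan-1-ol (both C1 epimers), via 2,4,6-trimethoxyphenyllithium 6 (not isolated)
Conditions: 5 (3 equiv), n-BuLi (3 equiv), THF, 0 °C → rt; then 4, THF, −78 → 0 °C; aq. NH4Cl
Reagents that add atoms: none
Why: Directed ortho-lithiation of 5 between two methoxy groups gives 6; one equivalent deprotonates lactol 4, whose lithium lactolate opens to the phenoxide aldehyde of 3, and a second equivalent adds to the carbonyl group (1,2-addition of an aryllithium to a lactol). The new carbinol centre needs no control because step 3 ionises it, and low temperature should keep deprotonation at C3 behind addition.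

Step 3
Reactants: 7 (2R,3S)-3-(2-hydroxy-4,6-dimethoxyphenyl)-2-isopropyl-5-methyl-1-(2,4,6-trimethoxyphenyl)hexan-1-ol
Product: 8 (2R,3R,4S)-4-isobutyl-3-isopropyl-5,7-dimethoxy-2-(2,4,6-trimethoxyphenyl)chroman (2,3-trans, 3,4-cis)
Conditions: p-TsOH·H2O (10 mol%), 4 Å MS, CH2Cl2, 0 °C → rt
Reagents that add atoms: none
Why: Acid-catalysed cyclodehydration: the trimethoxyphenyl carbinol ionises to a stabilised benzylic cation and the phenol oxygen closes the six-membered ring. The O1–C2 bond of the product can re-ionise, so C2 should equilibrate to the 2R isomer with aryl and isopropyl both equatorial (trans) and isobutyl pseudo-axial; the C2 epimer would place aryl and isobutyl syn-diaxial. C3 and C4 are not touched.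

Step 4
Reactants: 8 (2R,3R,4S)-4-isobutyl-3-isopropyl-5,7-dimethoxy-2-(2,4,6-trimethoxyphenyl)chroman
Product: 9 (2R,3R,4S)-2-(3,5-diformyl-2,4,6-trimethoxyphenyl)-4-isobutyl-3-isopropyl-5,7-dimethoxychroman-6,8-dicarbaldehyde
Conditions: Cl2CHOMe (12 equiv), TiCl4 (12 equiv), CH2Cl2, −20 °C → rt; then ice, aq. HCl
Reagents that add atoms: dichloromethyl methyl ether, ClC(Cl)OC; water, O
Why: Fourfold Rieche formylation: the four remaining aromatic C–H positions (C6, C8, C3', C5') each lie between two oxygen substituents, so exhaustive electrophilic substitution has no regiochemical alternative, and double formylation of 2,4,6-trimethoxyphenyl rings under these conditions is established. The first formyl group on ring B makes ionisation at C2 harder, which protects the stereocentres.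

Step 5
Reactants: 9 (2R,3R,4S)-2-(3,5-diformyl-2,4,6-trimethoxyphenyl)-4-isobutyl-3-isopropyl-5,7-dimethoxychroman-6,8-dicarbaldehyde
Product: 10 sideroxylonal A, (2R,3R,4S)-2-(3,5-diformyl-2,4,6-trihydroxyphenyl)-5,7-dihydroxy-4-isobutyl-3-isopropylchroman-6,8-dicarbaldehyde
Conditions: BCl3 (1 M in CH2Cl2, 15 equiv), CH2Cl2, −78 °C → rt; then H2O
Reagents that add atoms: none
Why: Chelation-assisted Lewis-acid ether cleavage: BCl3 bound to a formyl oxygen cleaves the ortho methoxy group through a six-membered chelate, and all five methoxy groups of 9 are ortho to a formyl group. The stereocentres are not involved.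

## Compound list

1 | 3,5-dimethoxyphenol | COc1cc(O)cc(OC)c1 | starting material
2 | (E)-2-isopropyl-5-methylhex-2-enal | CC(C)C/C=C(/C=O)C(C)C | starting material
3 | (2R,3S)-3-(2-hydroxy-4,6-dimethoxyphenyl)-2-isopropyl-5-methylhexanal (open form of 4) | CC(C)C[C@H](c1c(OC)cc(OC)cc1O)[C@H](C=O)C(C)C | intermediate
4 | (3R,4S)-4-isobutyl-3-isopropyl-5,7-dimethoxychroman-2-ol (3,4-cis, C2 anomeric mixture) | CC(C)C[C@@H]1c2c(OC)cc(OC)cc2OC(O)[C@@H]1C(C)C | intermediate
5 | 1,3,5-trimethoxybenzene | COc1cc(OC)cc(OC)c1 | starting material
6 | 2,4,6-trimethoxyphenyllithium | [Li]c1c(OC)cc(OC)cc1OC | intermediate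
7 | (2R,3S)-3-(2-hydroxy-4,6-dimethoxyphenyl)-2-isopropyl-5-methyl-1-(2,4,6-trimethoxyphenyl)hexan-1-ol (both C1 epimers) | CC(C)C[C@H](c1c(OC)cc(OC)cc1O)[C@H](C(O)c1c(OC)cc(OC)cc1OC)C(C)C | intermediate
8 | (2R,3R,4S)-4-isobutyl-3-isopropyl-5,7-dimethoxy-2-(2,4,6-trimethoxyphenyl)chroman | CC(C)C[C@@H]1c2c(OC)cc(OC)cc2O[C@@H](c2c(OC)cc(OC)cc2OC)[C@@H]1C(C)C | intermediate
9 | (2R,3R,4S)-2-(3,5-diformyl-2,4,6-trimethoxyphenyl)-4-isobutyl-3-isopropyl-5,7-dimethoxychroman-6,8-dicarbaldehyde | CC(C)C[C@@H]1c2c(OC)c(C=O)c(OC)c(C=O)c2O[C@@H](c2c(OC)c(C=O)c(OC)c(C=O)c2OC)[C@@H]1C(C)C | intermediate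
10 | sideroxylonal A, (2R,3R,4S)-2-(3,5-diformyl-2,4,6-trihydroxyphenyl)-5,7-dihydroxy-4-isobutyl-3-isopropylchroman-6,8-dicarbaldehyde | CC(C)C[C@@H]1c2c(O)c(C=O)c(O)c(C=O)c2O[C@@H](c2c(O)c(C=O)c(O)c(C=O)c2O)[C@@H]1C(C)C | target

## Step count and least certain steps

Total steps: 5. Longest linear sequence: 5 steps (1 + 2 → 4 → 7 → 8 → 9 → 10).

**Step 1 (key step).** Most likely failures:
- slow iminium formation and turnover, because the β-carbon of 2 is flanked by isobutyl and a cis isopropyl group;
- diversion into carbonyl addition and condensation;
- poor facial selectivity at C4;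
- protonation and equilibration at C3 settling on the 3,4-trans lactol, since the energy gap between the two C3 epimers cannot be predicted with confidence.

Fallback, setting out from 1 and returning at 4, using known reactions only:
- Diarylprolinol trimethylsilyl ether catalysis (the catalyst enantiomer that gives 4S) joins 1 to the unbranched (E)-5-methylhex-2-enal F1 and gives (4S)-4-isobutyl-5,7-dimethoxychroman-2-ol F2.
- Ag2CO3 on Celite in hot toluene oxidises it to (S)-4-isobutyl-5,7-dimethoxychroman-2-one F3.
- The lithium enolate of F3 (LiN(i-Pr)2, THF, −78 °C) is trapped with acetone to give (4S)-3-(2-hydroxypropan-2-yl)-4-isobutyl-5,7-dimethoxychroman-2-one F4.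
- p-TsOH in refluxing toluene dehydrates it to the conjugated (R)-4-isobutyl-5,7-dimethoxy-3-(propan-2-ylidene)chroman-2-one F5. C4 is unchanged; only its descriptor changes.
- Hydrogenation (H2, Pd on carbon) adds hydrogen to the face opposite the pseudo-axial isobutyl group and gives (3R,4S)-4-isobutyl-3-isopropyl-5,7-dimethoxychroman-2-one F6, which is cis by kinetic control.
- i-Bu2AlH at −78 °C reduces F6 to lactol 4.

**Step 4.** Most likely failures: stalling before the fourth formyl group as each ring is deactivated, and TiCl4-induced ionisation of the O1–C2 bond while ring B is still electron-rich, with ring opening, loss of the C3 proton or intermolecular arylation. The BCl3 exposure of step 5 carries a related risk of O1–C2 cleavage through the C8 formyl chelate.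

Fallback, setting out from 8 and returning at 10: the order of the end game is reversed. BBr3 in CH2Cl2 demethylates 8 to (2R,3R,4S)-4-isobutyl-3-isopropyl-2-(2,4,6-trihydroxyphenyl)chroman-5,7-diol F8. Vilsmeier–Haack formylation (POCl3, DMF, then aqueous hydrolysis) of its two free phloroglucinol-type rings, which are far more reactive than their methyl ethers, gives 10 directly. Step 5 is no longer needed.

**Step 2.** Most likely failures: deprotonation at C3 by the basic aryllithium instead of addition (loss of the C3 configuration through the enolate of 3), or slow addition of the doubly ortho-substituted nucleophile to the α-branched aldehyde.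

Fallback, setting out from 4 and returning at 8, with reversed polarity: Ac2O and pyridine convert 4 to (3R,4S)-4-isobutyl-3-isopropyl-5,7-dimethoxychroman-2-yl acetate F7. BF3·OEt2 with one equivalent of 5 in CH2Cl2 at low temperature ionises F7 to the cyclic oxocarbenium ion, which undergoes Friedel–Crafts C-arylation. The product can re-ionise at C2, so the trans isomer 8 should result. Steps 2 and 3 are bypassed, and the arene is kept stoichiometric to limit double arylation.

## Further compounds

F1 | step 1 | (E)-5-methylhex-2-enal | CC(C)C/C=C/C=O
F2 | step 1 | (4S)-4-isobutyl-5,7-dimethoxychroman-2-ol (anomeric mixture) | CC(C)C[C@@H]1c2c(OC)cc(OC)cc2OC(O)C1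
F3 | step 1 | (S)-4-isobutyl-5,7-dimethoxychroman-2-one | CC(C)C[C@@H]1c2c(OC)cc(OC)cc2OC(=O)C1
F4 | step 1 | (4S)-3-(2-hydroxypropan-2-yl)-4-isobutyl-5,7-dimethoxychroman-2-one (C3 epimers) | CC(C)C[C@@H]1c2c(OC)cc(OC)cc2OC(=O)C1C(C)(C)O
F5 | step 1 | (R)-4-isobutyl-5,7-dimethoxy-3-(propan-2-ylidene)chroman-2-one | CC(C)C[C@@H]1c2c(OC)cc(OC)cc2OC(=O)C1=C(C)C
F6 | step 1 | (3R,4S)-4-isobutyl-3-isopropyl-5,7-dimethoxychroman-2-one | CC(C)C[C@@H]1c2c(OC)cc(OC)cc2OC(=O)[C@@H]1C(C)C
F7 | step 2 | (3R,4S)-4-isobutyl-3-isopropyl-5,7-dimethoxychroman-2-yl acetate (anomeric mixture) | CC(C)C[C@@H]1c2c(OC)cc(OC)cc2OC(OC(C)=O)[C@@H]1C(C)C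
F8 | step 4 | (2R,3R,4S)-4-isobutyl-3-isopropyl-2-(2,4,6-trihydroxyphenyl)chroman-5,7-diol | CC(C)C[C@@H]1c2c(O)cc(O)cc2O[C@@H](c2c(O)cc(O)cc2O)[C@@H]1C(C)C
A1 | alternative 1 | 3,5-dimethoxy-2-(trimethylsilyl)phenyl trifluoromethanesulfonate | COc1cc(OC)c([Si](C)(C)C)c(OS(=O)(=O)C(F)(F)F)c1
A2 | alternative 1 | (E)-2-isopropyl-5-methyl-1-(2,4,6-trimethoxyphenyl)hex-1-en-3-one | CC(C)CC(=O)/C(=C/c1c(OC)cc(OC)cc1OC)C(C)C
A3 | alternative 1 | racemic 4-isobutyl-3-isopropyl-5,7-dimethoxy-2-(2,4,6-trimethoxyphenyl)-2H-chromene | CC(C)CC1=C(C(C)C)C(c2c(OC)cc(OC)cc2OC)Oc2cc(OC)cc(OC)c21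
A4 | alternative 2 | methyl (3R)-3-(2-hydroxy-4,6-dimethoxyphenyl)-5-methyl-2-(2,4,6-trimethoxybenzylidene)hexanoate | CC(C)C[C@H](c1c(OC)cc(OC)cc1O)C(C(=O)OC)=Cc1c(OC)cc(OC)cc1OC
A5 | alternative 2 | methyl (2R,3R,4S)-4-isobutyl-5,7-dimethoxy-2-(2,4,6-trimethoxyphenyl)chroman-3-carboxylate | CC(C)C[C@@H]1c2c(OC)cc(OC)cc2O[C@@H](c3c(OC)cc(OC)cc3OC)[C@@H]1C(=O)OC
A6 | alternative 3 | (1R,2R,3S)-3-(2-bromo-4,6-dimethoxyphenyl)-2-isopropyl-5-methyl-1-(2,4,6-trimethoxyphenyl)hexan-1-ol | CC(C)C[C@H](c1c(OC)cc(OC)cc1Br)[C@H]([C@@H](O)c1c(OC)cc(OC)cc1OC)C(C)C
A7 | alternative 3 | (2R,3R,4S)-4-isobutyl-3-isopropyl-5,7-dimethoxy-2-(2,4,6-trimethoxyphenyl)chroman (identical with 8) | CC(C)C[C@@H]1c2c(OC)cc(OC)cc2O[C@@H](c2c(OC)cc(OC)cc2OC)[C@@H]1C(C)C
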